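**Strategy.** The route rests on cutting C2–C3 of ring A. C3 hangs on the quaternary C4 (gem-dimethyl) and C2 reaches C10 through C1, so both can be delivered as terminal alkenes on the adjacent ring-B carbons C5 and C10. Ring-closing olefin metathesis joins an allyl group on C10 to a 1,1-dimethylallyl group on C5 of a preformed ring B, and the new alkene is hydrogenated in the same operation to give the 4,4,10-trimethyldecalin. The precursor is a monocyclic diol made from 2-methylcyclohexane-1,3-dione by allylation, desymmetrising reduction (fixes C10) and γ-addition of prenylmagnesium chloride. Later a C9 enol triflate carries the side chain, and the C5–C6 alkene leads to the 6β-acyloxy-7α-hydroxy pair.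

Key step: step 4

Remarks. Labdane numbering is used: ring A = C1–C5, C10; ring B = C5–C10; side chain C11–C16; α is the face opposite the C10 methyl. Assumption: the CBS desymmetrisation follows the usual model ((S)-catalyst gives the (R)-carbinol, hydride anti to the allyl group); if the sense were reversed, the (R)-catalyst would be taken. (E)-3-Methylpent-2-en-4-yn-1-ol and prenylmagnesium chloride solution are taken as commercial.

Step 1
Reactants: 1 2-methylcyclohexane-1,3-dione
Product: 2 2-allyl-2-methylcyclohexane-1,3-dione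
Conditions: allyl bromide, NaOH, H2O, 25 °C
Reagents that add atoms: allyl bromide, C=CCBr
Why: C-alkylation of the stabilised 1,3-dione enolate at the methyl-bearing carbon makes the future C10 a prochiral quaternary carbon (no stereocentre yet).

Step 2
Reactants: 2 2-allyl-2-methylcyclohexane-1,3-dione
Product: 3 (2R,3R)-2-allyl-3-hydroxy-2-methylcyclohexan-1-one (hydroxyl cis to allyl)
Conditions: (S)-2-methyl-CBS-oxazaborolidine (20 mol %), catecholborane, N,N-diethylaniline, toluene, −60 °C
Reagents that add atoms: none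
Why: Corey–Bakshi–Shibata reduction desymmetrises the dione, since the catalyst fixes the carbinol configuration and hydride enters anti to the allyl group, so only one enantiotopic carbonyl should react and C10 is set.

Step 3
Reactants: 3 (2R,3R)-2-allyl-3-hydroxy-2-methylcyclohexan-1-one
Product: 4 (1R,2R,3R)-2-allyl-2-methyl-1-(2-methylbut-3-en-2-yl)cyclohexane-1,3-diol (expected C5 epimer drawn; the other converges in step 6)
Conditions: Me2C=CHCH2MgCl (2.5 equiv), THF, −78 °C; aq NH4Cl at −78 °C
Reagents that add atoms: prenylmagnesium chloride, CC(C)=CC[Mg]Cl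
Why: allylic Grignard reagents add to ketones through their γ-carbon (six-membered SE2′ transition state), which puts the 1,1-dimethylallyl group (C4 with its two methyls, C3 and a vinyl terminus) on C5; attack on the face of the C10 methyl, away from the allyl chain and the C9 alkoxide, is expected, and this carbinol centre is erased in step 6.

Step 4
Reactants: 4 (1R,2R,3R)-2-allyl-2-methyl-1-(2-methylbut-3-en-2-yl)cyclohexane-1,3-diol
Product: 6 4,4,10-trimethyl-trans-decalin-5α,9α-diol, via cyclohexene diol 5 (not isolated)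
Conditions: second-generation Grubbs catalyst (5 mol %), CH2Cl2 (5 mM), 40 °C; solvent exchange, then H2 (1 atm), Pd/C, EtOAc, 25 °C
Reagents that add atoms: none
Why: Ring-closing olefin metathesis of a 1,7-diene: the ruthenium alkylidene loads on the unhindered allyl terminus on C10, the tethered 1,1-dimethylallyl alkene on C5 enters by [2+2] cycloaddition, and cycloreversion expels ethylene; the closest known reaction type is metathesis closure of cyclohexenes bearing an allylic quaternary carbon. Ring A (six-membered carbocycle) closes between C2 and C3 by alkene–alkene metathesis onto the existing ring B. No stereocentre is created: C10 comes from step 2, and either C5 carbinol epimer closes (to a trans- or cis-fused ene-diol) before that centre is erased in step 6. The selectivity needed is ring closure over cross-metathesis, which the 1,2-placement of the two chains on ring B, the C4 gem-dimethyl group and dilution should secure; free hydroxyls are tolerated. The cis-alkene, the only one in the molecule, is then saturated so that C2 and C3 become the two methylenes of the target.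

Step 5
Reactants: 6 4,4,10-trimethyl-trans-decalin-5α,9α-diol
Product: 7 5α-hydroxy-4,4,10-trimethyl-trans-decalin-9-one
Conditions: Dess–Martin periodinane, NaHCO3, CH2Cl2, 0 → 25 °C
Reagents that add atoms: none
Why: the periodinane oxidises only the secondary C9 carbinol, whose stereocentre has done its work, and leaves the tertiary C5 hydroxyl untouched under non-basic conditions that avoid retro-aldol cleavage.

Step 6
Reactants: 7 5α-hydroxy-4,4,10-trimethyl-trans-decalin-9-one
Product: 8 (S)-5,5,8a-trimethyl-3,5,6,7,8,8a-hexahydronaphthalen-1(2H)-one (4,4,10-trimethyl-Δ5-octalin-9-one)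
Conditions: SOCl2, pyridine, 0 °C
Reagents that add atoms: none
Why: E2 dehydration through the chlorosulfite can only go towards C6, because C4 and C10 are quaternary, and the concerted course should avoid 1,2-methyl shifts to a C5 cation.

Step 7
Reactants: 8 (S)-5,5,8a-trimethyl-3,5,6,7,8,8a-hexahydronaphthalen-1(2H)-one
Product: 10 4,4,8,10-tetramethyl-Δ5-octalin-9-one (C8 epimers), via lithium enolate 9 (not isolated)
Conditions: LiN(iPr)2, THF, −78 °C; MeI, −78 → 0 °C
Reagents that add atoms: iodomethane, CI
Why: the ketone can enolise only towards C8 (C10 is quaternary and the C5=C6 alkene is not conjugated), so enolate alkylation places C17 on C8; the new centre becomes sp2 in step 8.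

Step 8
Reactants: 10 4,4,8,10-tetramethyl-Δ5-octalin-9-one
Product: 12 (S)-2,5,5,8a-tetramethyl-3,5,6,7,8,8a-hexahydronaphthalen-1-yl trifluoromethanesulfonate (C5=C6 and C8=C9 diene), via potassium enolate 11 (not isolated)
Conditions: KN(SiMe3)2, THF, −78 → −40 °C; PhNTf2, −78 → 0 °C
Reagents that add atoms: N-phenylbis(trifluoromethanesulfonimide), O=S(=O)(N(c1ccccc1)S(=O)(=O)C(F)(F)F)C(F)(F)F
Why: O-sulfonylation of the only possible enolate fixes the tetrasubstituted C8=C9 alkene regiospecifically, as for 2,2,6-trisubstituted cyclohexanones, and provides the handle for the side chain.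

Step 9
Reactants: 12 (S)-2,5,5,8a-tetramethyl-3,5,6,7,8,8a-hexahydronaphthalen-1-yl trifluoromethanesulfonate
Product: 14 6α-hydroxy-5α-H trans-fused enol triflate, via C6 alkylborane 13 (not isolated)
Conditions: BH3·THF, THF, 0 → 25 °C; then NaBO3·4H2O, H2O, 25 °C
Reagents that add atoms: sodium perborate, [Na+].[Na+].O[B-]1(O)OO[B-](O)(O)OO1 (oxygen of the product); borane–tetrahydrofuran, B.C1CCOC1 (boron of intermediate 13 only)
Why: hydroboration–oxidation puts boron on C6 and hydrogen on C5 syn from the α-face, opposite the axial 4β- and 10β-methyl groups, which sets the trans ring fusion (5α-H); the electron-poor tetrasubstituted enol triflate alkene should not react.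

Step 10
Reactants: 14 6α-hydroxy-5α-H trans-fused enol triflate
Product: 15 6-oxo trans-fused enol triflate
Conditions: Dess–Martin periodinane, NaHCO3, CH2Cl2, 25 °C
Reagents that add atoms: none
Why: oxidation of the secondary alcohol gives the C6 ketone; C5 keeps the thermodynamically preferred trans fusion and the triflate locks the alkene at C8=C9.

Step 11
Reactants: 15 6-oxo trans-fused enol triflate
Product: 18 7α-(triethylsilyloxy)-6-oxo enol triflate, via potassium dienolate 16 (not isolated), via potassium 7α-alkoxide 17 (not isolated)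
Conditions: KN(SiMe3)2 (1.05 equiv), THF, −78 °C; 2-(phenylsulfonyl)-3-phenyloxaziridine, −78 °C; then Et3SiCl, −78 → −20 °C
Reagents that add atoms: 2-(phenylsulfonyl)-3-phenyloxaziridine, O=S(=O)(N1OC1c1ccccc1)c1ccccc1; chlorotriethylsilane, CC[Si](Cl)(CC)CC
Why: kinetic deprotonation at C7 (α to the ketone and allylic) gives the dienolate, which the oxaziridine hydroxylates at its α-carbon along the axial α-face trajectory opposite the 4β- and 10β-methyl groups (Davis oxidation, sets 7α), and in-situ silylation caps the alkoxide before the α-ketol can equilibrate.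

Step 12
Reactants: 18 7α-(triethylsilyloxy)-6-oxo enol triflate
Product: 19 6β-hydroxy-7α-(triethylsilyloxy) enol triflate
Conditions: NaBH4, MeOH/THF, −20 °C
Reagents that add atoms: none
Why: hydride should attack the C6 carbonyl from the α-face because the β-face is closed by the 1,3-diaxial 4β- and 10β-methyl groups, giving the axial 6β-alcohol trans-diaxial to the 7α-silyloxy group.

Step 13
Reactants: 19 6β-hydroxy-7α-(triethylsilyloxy) enol triflate
Product: 20 6β-(3-methylbutanoyloxy)-7α-(triethylsilyloxy) enol triflate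
Conditions: isovaleryl chloride, DMAP, pyridine, 50 °C
Reagents that add atoms: 3-methylbutanoyl chloride, CC(C)CC(=O)Cl
Why: DMAP-catalysed acylation through the acylpyridinium ion esterifies the only free hydroxyl, and the trans-diaxial arrangement of O6 and O7 excludes silyl or acyl migration.

Step 14
Reactants: 21 (E)-3-methylpent-2-en-4-yn-1-ol
Product: 22 (E)-tert-butyldimethyl[(3-methylpent-2-en-4-yn-1-yl)oxy]silane
Conditions: t-BuMe2SiCl, imidazole, DMF, 25 °C
Reagents that add atoms: tert-butyldimethylsilyl chloride, CC(C)(C)[Si](C)(C)Cl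
Why: standard silylation masks the primary allylic alcohol (future C15–OH) through hydroboration and cross-coupling.

Step 15
Reactants: 22 (E)-tert-butyldimethyl[(3-methylpent-2-en-4-yn-1-yl)oxy]silane
Product: 23 (E)-tert-butyldimethyl[(3-methylpenta-2,4-dien-1-yl)oxy]silane
Conditions: H2 (1 atm), Pd/CaCO3 poisoned with Pb(OAc)2, quinoline, hexane, 25 °C
Reagents that add atoms: none
Why: poisoned-palladium semihydrogenation stops at the terminal vinyl group and leaves the (E)-trisubstituted alkene (future C13=C14) untouched.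

Step 16
Reactants: 23 (E)-tert-butyldimethyl[(3-methylpenta-2,4-dien-1-yl)oxy]silane; 20 6β-(3-methylbutanoyloxy)-7α-(triethylsilyloxy) enol triflate
Product: 25 15-O-tert-butyldimethylsilyl-7-O-triethylsilyl ether of the target, via B-alkyl-9-BBN borane 24 (not isolated)
Conditions: 23, 9-BBN, THF, 0 → 25 °C; then 20, PdCl2(dppf) (10 mol %), AsPh3, Cs2CO3, DMF/H2O, 25–40 °C
Reagents that add atoms: 9-borabicyclo[3.3.1]nonane, B1C2CCCC1CCC2 (boron of intermediate 24 only)
Why: B-alkyl Suzuki–Miyaura coupling, in which 9-BBN hydroborates only the terminal vinyl group at its CH2 terminus and the alkylborane couples with the enol triflate without moving the alkene, so C9–C11 forms while the C8=C9 and (E)-C13=C14 bonds stay as they are.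

Step 17
Reactants: 25 15-O-tert-butyldimethylsilyl-7-O-triethylsilyl ether of the target
Product: 26 6β-(3-methylbutanoyloxy)labda-8,13(E)-diene-7α,15-diol (CNP0173680.1)
Conditions: HF·pyridine, pyridine/THF, 0 → 25 °C
Reagents that add atoms: none
Why: buffered fluoride removes both silyl ethers while the hindered ester stays and cannot migrate, because O6 and O7 are trans-diaxial.

**Compound list**

1 | 2-methylcyclohexane-1,3-dione | CC1C(=O)CCCC1=O | starting material
2 | 2-allyl-2-methylcyclohexane-1,3-dione | C=CCC1(C)C(=O)CCCC1=O | intermediate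
3 | (2R,3R)-2-allyl-3-hydroxy-2-methylcyclohexan-1-one | C=CC[C@]1(C)[C@H](O)CCCC1=O | intermediate
4 | (1R,2R,3R)-2-allyl-2-methyl-1-(2-methylbut-3-en-2-yl)cyclohexane-1,3-diol | C=CC[C@]1(C)[C@H](O)CCC[C@@]1(O)C(C)(C)C=C | intermediate
5 | 4,4,10-trimethyl-trans-decal-2-ene-5α,9α-diol (ring A alkene C2=C3) | C[C@]12CC=CC(C)(C)[C@]1(O)CCC[C@H]2O | intermediate (not isolated)
6 | 4,4,10-trimethyl-trans-decalin-5α,9α-diol | C[C@]12CCCC(C)(C)[C@]1(O)CCC[C@H]2O | intermediate
7 | 5α-hydroxy-4,4,10-trimethyl-trans-decalin-9-one | C[C@]12CCCC(C)(C)[C@]1(O)CCCC2=O | intermediate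
8 | (S)-5,5,8a-trimethyl-3,5,6,7,8,8a-hexahydronaphthalen-1(2H)-one | C[C@]12CCCC(C)(C)C1=CCCC2=O | intermediate
9 | lithium enolate of 8 (O–C9=C8) | C[C@]12CCCC(C)(C)C1=CCC=C2O[Li] | intermediate (not isolated)
10 | 4,4,8,10-tetramethyl-Δ5-octalin-9-one (C8 epimers, 10S) | C[C@]12CCCC(C)(C)C1=CCC(C)C2=O | intermediate
11 | potassium enolate of 10 (O–C9=C8) | C[C@]12CCCC(C)(C)C1=CCC(C)=C2[O-].[K+] | intermediate (not isolated)
12 | (S)-2,5,5,8a-tetramethyl-3,5,6,7,8,8a-hexahydronaphthalen-1-yl trifluoromethanesulfonate | C[C@]12CCCC(C)(C)C1=CCC(C)=C2OS(=O)(=O)C(F)(F)F | intermediate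
13 | 6α-boryl (BH2) 5α-H adduct of 12 | C[C@]12CCCC(C)(C)[C@@H]1[C@@H](B)CC(C)=C2OS(=O)(=O)C(F)(F)F | intermediate (not isolated)
14 | 6α-hydroxy-4,4,8,10-tetramethyl-trans-octal-8-en-9-yl triflate (5α-H) | C[C@]12CCCC(C)(C)[C@@H]1[C@@H](O)CC(C)=C2OS(=O)(=O)C(F)(F)F | intermediate
15 | 6-oxo-4,4,8,10-tetramethyl-trans-octal-8-en-9-yl triflate (5α-H) | C[C@]12CCCC(C)(C)[C@@H]1C(=O)CC(C)=C2OS(=O)(=O)C(F)(F)F | intermediate
16 | potassium dienolate of 15 (O–C6=C7–C8=C9) | C[C@]12CCCC(C)(C)[C@@H]1C([O-])=CC(C)=C2OS(=O)(=O)C(F)(F)F.[K+] | intermediate (not isolated)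
17 | potassium alkoxide of the 7α-hydroxy-6-ketone | C[C@]12CCCC(C)(C)[C@@H]1C(=O)[C@@H]([O-])C(C)=C2OS(=O)(=O)C(F)(F)F.[K+] | intermediate (not isolated)
18 | 7α-(triethylsilyloxy)-6-oxo enol triflate | C[C@]12CCCC(C)(C)[C@@H]1C(=O)[C@@H](O[Si](CC)(CC)CC)C(C)=C2OS(=O)(=O)C(F)(F)F | intermediate
19 | 6β-hydroxy-7α-(triethylsilyloxy) enol triflate | C[C@]12CCCC(C)(C)[C@@H]1[C@H](O)[C@@H](O[Si](CC)(CC)CC)C(C)=C2OS(=O)(=O)C(F)(F)F | intermediate
20 | 6β-(3-methylbutanoyloxy)-7α-(triethylsilyloxy) enol triflate | C[C@]12CCCC(C)(C)[C@@H]1[C@H](OC(=O)CC(C)C)[C@@H](O[Si](CC)(CC)CC)C(C)=C2OS(=O)(=O)C(F)(F)F | intermediate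
21 | (E)-3-methylpent-2-en-4-yn-1-ol | C#C/C(C)=C/CO | starting material
22 | (E)-tert-butyldimethyl[(3-methylpent-2-en-4-yn-1-yl)oxy]silane | C#C/C(C)=C/CO[Si](C)(C)C(C)(C)C | intermediate
23 | (E)-tert-butyldimethyl[(3-methylpenta-2,4-dien-1-yl)oxy]silane | C=C/C(C)=C/CO[Si](C)(C)C(C)(C)C | intermediate
24 | B-[(E)-5-(tert-butyldimethylsilyloxy)-3-methylpent-3-en-1-yl]-9-borabicyclo[3.3.1]nonane | C(C/C(C)=C/CO[Si](C)(C)C(C)(C)C)B1C2CCCC1CCC2 | intermediate (not isolated)
25 | 15-O-tert-butyldimethylsilyl-7-O-triethylsilyl ether of the target | C[C@]12CCCC(C)(C)[C@@H]1[C@H](OC(=O)CC(C)C)[C@@H](O[Si](CC)(CC)CC)C(C)=C2CC/C(C)=C/CO[Si](C)(C)C(C)(C)C | intermediate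
26 | 6β-(3-methylbutanoyloxy)labda-8,13(E)-diene-7α,15-diol (CNP0173680.1) | CC1=C(CC/C(C)=C/CO)[C@@]2(C)CCCC(C)(C)[C@@H]2[C@H](OC(=O)CC(C)C)[C@H]1O | target

**Step count.** Total: 17 steps. Longest linear sequence: 15 steps (steps 1–13, 16 and 17); steps 14 and 15 make the side-chain fragment.

**Steps most likely to fail, and fallbacks**

Step 13. Acyl transfer to the axial 6β-hydroxyl, shielded by the syn-axial 4β- and 10β-methyl groups, may be too slow, and forcing conditions may cost the allylic silyl ether. The fallback puts the acyl group on oxygen before C6 becomes a hindered carbinol. It sets out from 15: the potassium dienolate (KN(SiMe3)2, THF, −78 °C) would be O-acylated with isovaleric anhydride to the dienyl isovalerate F1. Hydroboration of the enol-ester alkene from the α-face (BH3·THF, 0 °C; hydrogen to C6, boron to C7) and neutral oxidation with Me3NO should give the 6β-isovaleryloxy-7α-alcohol F2 directly. Silylation (Et3SiOTf, 2,6-lutidine) returns to 20.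

Step 3. The γ-addition must join a quaternary carbon to a carbonyl carbon next to the quaternary C10; reversal of the addition to the linear α-adduct, or simple enolisation, may take over. The fallback uses a small, non-reversible nucleophile and builds the vinyl group afterwards. It sets out from 3: lithiated isobutyronitrile (LiN(iPr)2, isobutyronitrile, 3 equiv, THF, −78 °C) would add to the ketone to give the hydroxy nitrile F3. Reduction with (iBu)2AlH (toluene, −78 °C, aqueous work-up) gives the hydroxy aldehyde F4, and Wittig methylenation (Ph3P=CH2, THF, −78 → 0 °C) returns to 4.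

Step 16. Oxidative addition and transmetalation at the tetrasubstituted triflate next to the quaternary C10 may be slow, so that β-hydride elimination or protodeboronation of the alkylborane and hydrolysis of the triflate compete. The fallback moves the sp2–sp3 coupling to the unhindered C12–C13 bond. It sets out from 20: Stille coupling with Bu3SnCH=CH2 (Pd(PPh3)4, LiCl, THF, 60 °C) would give the C9-vinyl diene F5. 9-BBN hydroborates only its terminal vinyl group to the borane F6, which is coupled (PdCl2(dppf), Cs2CO3, DMF/H2O) with the vinyl iodide F7 ((E)-3-iodobut-2-en-1-ol tert-butyldimethylsilyl ether, made separately from but-2-yn-1-ol). This returns to 25.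

Further compounds
F1 | step 13 | dienyl isovalerate of 15 (isovaleryloxy on C6, C6=C7 and C8=C9 diene) | C[C@]12CCCC(C)(C)[C@@H]1C(OC(=O)CC(C)C)=CC(C)=C2OS(=O)(=O)C(F)(F)F
F2 | step 13 | 6β-(3-methylbutanoyloxy)-7α-hydroxy enol triflate | C[C@]12CCCC(C)(C)[C@@H]1[C@H](OC(=O)CC(C)C)[C@@H](O)C(C)=C2OS(=O)(=O)C(F)(F)F
F3 | step 3 | 2-[(1R,2R,3R)-2-allyl-1,3-dihydroxy-2-methylcyclohexyl]-2-methylpropanenitrile | C=CC[C@]1(C)[C@H](O)CCC[C@@]1(O)C(C)(C)C#N
F4 | step 3 | 2-[(1S,2R,3R)-2-allyl-1,3-dihydroxy-2-methylcyclohexyl]-2-methylpropanal | C=CC[C@]1(C)[C@H](O)CCC[C@@]1(O)C(C)(C)C=O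
F5 | step 16 | 9-vinyl analogue of 20 (vinyl in place of the triflate) | C[C@]12CCCC(C)(C)[C@@H]1[C@H](OC(=O)CC(C)C)[C@@H](O[Si](CC)(CC)CC)C(C)=C2C=C
F6 | step 16 | 9-BBN adduct of F5 (boron on C12) | C[C@]12CCCC(C)(C)[C@@H]1[C@H](OC(=O)CC(C)C)[C@@H](O[Si](CC)(CC)CC)C(C)=C2CCB1C3CCCC1CCC3
F7 | step 16 | (E)-tert-butyl[(3-iodobut-2-en-1-yl)oxy]dimethylsilane | I/C(C)=C/CO[Si](C)(C)C(C)(C)C
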